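The plan cuts the tetrahydrofuran ring (O1, C2 bearing aryl, C3 bearing CH2OH, C4 bearing the aroyl group, C5) at O1–C2 and C3–C4. The segment O1–C2–C3 with its hydroxymethyl carbon is a cinnamaldehyde (β-carbon, α-carbon, formyl carbon). C5–C4 with the ketone carbon is a 3-aryl-3-nitroallyl alcohol whose nitro-bearing carbon is a masked carbonyl. One aminocatalytic operation adds the hydroxyl of nitroallylic alcohol 14 to enal 5 and closes the enamine onto the nitroalkene, giving the ring, both bonds and the C2, C3 and C4 stereocentres. The precursor is the pair 5 and 14, both benzyl-protected syringyl building blocks.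

Key step: step 7

Remark on the chemistry: ring atoms are numbered O1, C2 (aryl), C3 (CH2OH), C4 (aroyl), C5 throughout; the S-configured diarylprolinol silyl ether is assumed to show its usual sense of induction (attack on the Si face of the enal β-carbon), which gives 2S, and the mirror-image catalyst would be taken if the opposite were found; 4, 6 and 10 are taken as commercial.

Step 1
Reactants: 1 syringaldehyde, 2 benzyl bromide
Product: 3 4-(benzyloxy)-3,5-dimethoxybenzaldehyde
Conditions: BnBr, K2CO3, DMF, 60 °C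
Reagents that add atoms: benzyl bromide (2), BrCc1ccccc1
Why: Williamson ether synthesis, in which the phenoxide formed with carbonate displaces bromide from the benzylic halide (SN2) while the aldehyde is inert.

Step 2
Reactants: 3 4-(benzyloxy)-3,5-dimethoxybenzaldehyde, 4 (triphenylphosphoranylidene)acetaldehyde
Product: 5 (E)-3-[4-(benzyloxy)-3,5-dimethoxyphenyl]prop-2-enal
Conditions: Ph3P=CHCHO (1.2 equiv), toluene, 80 °C
Reagents that add atoms: (triphenylphosphoranylidene)acetaldehyde (4), O=CC=P(c1ccccc1)(c1ccccc1)c1ccccc1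
Why: Wittig olefination with a formyl-stabilised ylide should give the E enal directly, a small excess of ylide and moderate temperature limiting a second homologation.

Step 3
Reactants: 6 4-bromo-2,6-dimethoxyphenol, 2 benzyl bromide
Product: 7 2-(benzyloxy)-5-bromo-1,3-dimethoxybenzene
Conditions: BnBr, K2CO3, DMF, 60 °C
Reagents that add atoms: benzyl bromide (2), BrCc1ccccc1
Why: Williamson ether synthesis on the phenol, the aryl bromide being inert to carbonate and benzyl bromide.

Step 4
Reactants: 7 2-(benzyloxy)-5-bromo-1,3-dimethoxybenzene, 8 nitromethane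
Product: 9 2-(benzyloxy)-1,3-dimethoxy-5-(nitromethyl)benzene
Conditions: MeNO2 (solvent), Pd2(dba)3 (2.5 mol%), 2-dicyclohexylphosphino-2',4',6'-triisopropylbiphenyl (6 mol%), Cs2CO3, 3 Å sieves, 50 °C
Reagents that add atoms: nitromethane (8), C[N+](=O)[O-]
Why: Palladium-catalysed cross-coupling of an aryl bromide with nitromethane as its nitronate should give the arylnitromethane in one step, avoiding the nitrite ester that an electron-rich benzylic halide tends to give with a nitrite salt, while the excess of nitromethane suppresses a second arylation.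

Step 5
Reactants: 9 2-(benzyloxy)-1,3-dimethoxy-5-(nitromethyl)benzene, 10 2-[(tert-butyldimethylsilyl)oxy]acetaldehyde
Product: 13 (E)-tert-butyl({3-[4-(benzyloxy)-3,5-dimethoxyphenyl]-3-nitroprop-2-en-1-yl}oxy)dimethylsilane, via nitro aldol 11 (not isolated), via mesylate 12 (not isolated)
Conditions: Et3N (0.3 equiv), THF, 0 °C to rt; then MsCl, Et3N, −20 to 0 °C
Reagents that add atoms: 2-[(tert-butyldimethylsilyl)oxy]acetaldehyde (10), O=CCO[Si](C)(C)C(C)(C)C
Why: Henry (nitroaldol) addition of the acidic benzylic nitronate, then mesylation of the only free hydroxyl and E1cB elimination to the conjugated nitroalkene; the silyl ether keeps the primary oxygen out of both events (a free glycolaldehyde adduct would be a diol that cannot be dehydrated selectively), and the alkene geometry is immaterial because the later Michael step destroys it.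

Step 6
Reactants: 13 (E)-tert-butyl({3-[4-(benzyloxy)-3,5-dimethoxyphenyl]-3-nitroprop-2-en-1-yl}oxy)dimethylsilane
Product: 14 (E)-3-[4-(benzyloxy)-3,5-dimethoxyphenyl]-3-nitroprop-2-en-1-ol
Conditions: TsOH·H2O (10 mol%), MeOH, 0 °C to rt
Reagents that add atoms: none
Why: Acid-catalysed methanolysis of a primary silyl ether, chosen because the nitroalkene and the benzyl ethers tolerate acid but not base or fluoride-borne alkoxide.

Step 7
Reactants: 5 (E)-3-[4-(benzyloxy)-3,5-dimethoxyphenyl]prop-2-enal, 14 (E)-3-[4-(benzyloxy)-3,5-dimethoxyphenyl]-3-nitroprop-2-en-1-ol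
Product: 15 (2S,3S,4R)-2-[4-(benzyloxy)-3,5-dimethoxyphenyl]-4-{[4-(benzyloxy)-3,5-dimethoxyphenyl](nitro)methyl}tetrahydrofuran-3-carbaldehyde (nitro-bearing carbon as a mixture)
Conditions: 5 (1.3 equiv), (S)-2-[diphenyl(trimethylsilyloxy)methyl]pyrrolidine (20 mol%), PhCO2H (20 mol%), toluene, rt
Reagents that add atoms: none
Why: Proposed new method: the amine and 5 form an (E)-iminium ion, the primary hydroxyl of 14 adds reversibly to its β-carbon (O1–C2), and the enamine released attacks the β-carbon of the tethered nitroalkene (C3–C4) in an irreversible step that pulls the unfavourable alcohol addition forward before hydrolysis frees 15 and the catalyst. The closest known reaction type is the iminium–enamine oxa-Michael/Michael domino of enals with 2-(2-nitrovinyl)phenols to chromans under the same catalyst, extended here to an aliphatic alcohol and an α-aryl nitroalkene; intramolecular enamine additions to nitroalkenes, and amine-catalysed alcohol additions to enals driven by a following C–C bond formation, are each known separately. The tetrahydrofuran closes in the 5-exo-trig mode, the carbon that bears nitro and aryl staying outside the ring. C2 is set by the catalyst, whose CPh2OSiMe3 group covers the Re face of the β-carbon of the s-trans iminium ion so that oxygen enters on the Si face (2S); C3 is set by the same shielding of the enamine and by approach anti to the C2 aryl group, two effects that agree, and it can still settle into this trans position through the enamine; C4 is set in the envelope-like closing transition state that keeps the nitrobenzyl arm pseudo-equatorial and trans to C3, and the nitro-bearing carbon is left uncontrolled because it becomes the carbonyl. The step needs oxygen 1,4-addition and ring closure to win over self-addition of 14 and over amine addition to the nitroalkene: all competing additions are reversible and only the five-membered closure is not, the O–CH2–CH= tether places the acceptor carbon exactly five atoms from the enamine carbon, and the benzyl ethers leave no phenoxide to compete as nucleophile.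

Step 8
Reactants: 15 (2S,3S,4R)-2-[4-(benzyloxy)-3,5-dimethoxyphenyl]-4-{[4-(benzyloxy)-3,5-dimethoxyphenyl](nitro)methyl}tetrahydrofuran-3-carbaldehyde
Product: 16 [(2S,3R,4R)-2-[4-(benzyloxy)-3,5-dimethoxyphenyl]-4-{[4-(benzyloxy)-3,5-dimethoxyphenyl](nitro)methyl}tetrahydrofuran-3-yl]methanol
Conditions: NaBH4, MeOH, 0 °C (on the freshly prepared aldehyde)
Reagents that add atoms: none
Why: Chemoselective borohydride reduction of the aldehyde in the presence of the nitro group, which removes the only epimerisable hydrogen at C3 and so fixes that centre (the descriptor changes by priority only).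

Step 9
Reactants: 16 [(2S,3R,4R)-2-[4-(benzyloxy)-3,5-dimethoxyphenyl]-4-{[4-(benzyloxy)-3,5-dimethoxyphenyl](nitro)methyl}tetrahydrofuran-3-yl]methanol
Product: 18 [4-(benzyloxy)-3,5-dimethoxyphenyl]{(3S,4R,5S)-5-[4-(benzyloxy)-3,5-dimethoxyphenyl]-4-(hydroxymethyl)tetrahydrofuran-3-yl}methanone, via potassium nitronate 17 (not isolated)
Conditions: KOH (1.1 equiv), MeOH, 0 °C; then KHSO5 (as 2KHSO5·KHSO4·K2SO4), K2HPO4, H2O, 0 °C to rt; then K2CO3, MeOH, rt
Reagents that add atoms: potassium peroxymonosulfate, [K+].[O-]S(=O)(=O)OO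
Why: Oxidative Nef reaction, in which peroxymonosulfate transfers oxygen to the nitronate carbon and nitrite leaves, should give the aryl ketone without touching the primary alcohol or the benzyl ethers; C4, now α to the carbonyl, is then equilibrated by carbonate through its enolate to the arrangement trans to the C3 hydroxymethyl group (only the trans isomer stays an open, unstrained hydroxy ketone), while C2 and C3 cannot epimerise.

Step 10
Reactants: 18 [4-(benzyloxy)-3,5-dimethoxyphenyl]{(3S,4R,5S)-5-[4-(benzyloxy)-3,5-dimethoxyphenyl]-4-(hydroxymethyl)tetrahydrofuran-3-yl}methanone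
Product: 19 (4-hydroxy-3,5-dimethoxyphenyl)[(3S,4R,5S)-5-(4-hydroxy-3,5-dimethoxyphenyl)-4-(hydroxymethyl)tetrahydrofuran-3-yl]methanone
Conditions: H2 (1 atm), Pd/C (10%), EtOAc/MeOH, rt
Reagents that add atoms: none
Why: Hydrogenolysis of the two aryl benzyl ethers at atmospheric pressure in a neutral solvent should be faster than reduction of the electron-rich aryl ketone or cleavage of the C2–O1 benzylic ether, so the three stereocentres are untouched.

Compound list
1 | syringaldehyde (4-hydroxy-3,5-dimethoxybenzaldehyde) | COc1cc(C=O)cc(OC)c1O | starting material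
2 | benzyl bromide | BrCc1ccccc1 | starting material
3 | 4-(benzyloxy)-3,5-dimethoxybenzaldehyde | COc1cc(C=O)cc(OC)c1OCc1ccccc1 | intermediate
4 | (triphenylphosphoranylidene)acetaldehyde | O=CC=P(c1ccccc1)(c1ccccc1)c1ccccc1 | starting material
5 | (E)-3-[4-(benzyloxy)-3,5-dimethoxyphenyl]prop-2-enal | O=C/C=C/c1cc(OC)c(OCc2ccccc2)c(OC)c1 | intermediate
6 | 4-bromo-2,6-dimethoxyphenol | COc1cc(Br)cc(OC)c1O | starting material
7 | 2-(benzyloxy)-5-bromo-1,3-dimethoxybenzene | COc1cc(Br)cc(OC)c1OCc1ccccc1 | intermediate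
8 | nitromethane | C[N+](=O)[O-] | starting material
9 | 2-(benzyloxy)-1,3-dimethoxy-5-(nitromethyl)benzene | COc1cc(C[N+](=O)[O-])cc(OC)c1OCc1ccccc1 | intermediate
10 | 2-[(tert-butyldimethylsilyl)oxy]acetaldehyde | O=CCO[Si](C)(C)C(C)(C)C | starting material
11 | 1-[4-(benzyloxy)-3,5-dimethoxyphenyl]-3-[(tert-butyldimethylsilyl)oxy]-1-nitropropan-2-ol (both diastereomers, not isolated) | [O-][N+](=O)C(c1cc(OC)c(OCc2ccccc2)c(OC)c1)C(O)CO[Si](C)(C)C(C)(C)C | intermediate
12 | 1-[4-(benzyloxy)-3,5-dimethoxyphenyl]-3-[(tert-butyldimethylsilyl)oxy]-1-nitropropan-2-yl methanesulfonate (not isolated) | [O-][N+](=O)C(c1cc(OC)c(OCc2ccccc2)c(OC)c1)C(OS(C)(=O)=O)CO[Si](C)(C)C(C)(C)C | intermediate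
13 | (E)-tert-butyl({3-[4-(benzyloxy)-3,5-dimethoxyphenyl]-3-nitroprop-2-en-1-yl}oxy)dimethylsilane | CC(C)(C)[Si](C)(C)OC/C=C(/[N+](=O)[O-])c1cc(OC)c(OCc2ccccc2)c(OC)c1 | intermediate
14 | (E)-3-[4-(benzyloxy)-3,5-dimethoxyphenyl]-3-nitroprop-2-en-1-ol | OC/C=C(/[N+](=O)[O-])c1cc(OC)c(OCc2ccccc2)c(OC)c1 | intermediate
15 | (2S,3S,4R)-2-[4-(benzyloxy)-3,5-dimethoxyphenyl]-4-{[4-(benzyloxy)-3,5-dimethoxyphenyl](nitro)methyl}tetrahydrofuran-3-carbaldehyde (all-trans ring, nitro carbon as a mixture) | [O-][N+](=O)C(c1cc(OC)c(OCc2ccccc2)c(OC)c1)[C@@H]1CO[C@H](c2cc(OC)c(OCc3ccccc3)c(OC)c2)[C@H]1C=O | intermediate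
16 | [(2S,3R,4R)-2-[4-(benzyloxy)-3,5-dimethoxyphenyl]-4-{[4-(benzyloxy)-3,5-dimethoxyphenyl](nitro)methyl}tetrahydrofuran-3-yl]methanol | [O-][N+](=O)C(c1cc(OC)c(OCc2ccccc2)c(OC)c1)[C@@H]1CO[C@H](c2cc(OC)c(OCc3ccccc3)c(OC)c2)[C@H]1CO | intermediate
17 | potassium nitronate of 16 (not isolated) | [K+].[O-][N+]([O-])=C(c1cc(OC)c(OCc2ccccc2)c(OC)c1)[C@@H]1CO[C@H](c2cc(OC)c(OCc3ccccc3)c(OC)c2)[C@H]1CO | intermediate
18 | [4-(benzyloxy)-3,5-dimethoxyphenyl]{(3S,4R,5S)-5-[4-(benzyloxy)-3,5-dimethoxyphenyl]-4-(hydroxymethyl)tetrahydrofuran-3-yl}methanone | COc1cc(C(=O)[C@@H]2CO[C@H](c3cc(OC)c(OCc4ccccc4)c(OC)c3)[C@H]2CO)cc(OC)c1OCc1ccccc1 | intermediate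
19 | (4-hydroxy-3,5-dimethoxyphenyl)[(3S,4R,5S)-5-(4-hydroxy-3,5-dimethoxyphenyl)-4-(hydroxymethyl)tetrahydrofuran-3-yl]methanone (C2 aryl, C3 CH2OH and C4 aroyl all trans) | COc1cc(C(=O)[C@@H]2CO[C@H](c3cc(OC)c(O)c(OC)c3)[C@H]2CO)cc(OC)c1O | target

Total step count: 10. Longest linear sequence: 8 steps (steps 3 to 10, from 6 to 19).

Steps most likely to fail

Step 7 (proposed new method). The alcohol conjugate addition may be too unfavourable to feed the ring closure, so that the hydroxy nitroalkene is consumed by self-addition or isomerisation. Alternatively, reversible addition may erode facial control at C2. The fallback uses known chemistry only, sets out from 3 (with 9 as partner) and returns at 15.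
- Brown allylation of 3 with the antipode of B-allyldiisopinocampheylborane that delivers the S carbinol (Et2O, −78 °C; then NaOH, H2O2) should give (S)-1-[4-(benzyloxy)-3,5-dimethoxyphenyl]but-3-en-1-ol F1.
- O-Alkylation (NaH, tert-butyl bromoacetate, THF, 0 °C) should give tert-butyl ester F2, and i-Bu2AlH at −78 °C the α-alkoxy aldehyde F3.
- Henry addition of 9 (Et3N, THF) should give nitro aldol F4, whose mesylate F5 (MsCl, Et3N) should eliminate to the nitroalkene F6, as in step 5.
- Lemieux–Johnson cleavage of the terminal alkene (OsO4 cat., NaIO4, 2,6-lutidine, dioxane/H2O) should give the formyl nitroalkene F7.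
- Exposure of F7 to the same S amine catalyst (PhCO2H, toluene, rt) should effect the well-precedented intramolecular enamine Michael addition to a nitroalkene (5-exo-trig) and deliver 15. C2 then comes from the allylation and only C3 and C4 are set in the closure.

Step 5. Retro-nitroaldol cleavage during activation, or base-induced migration of the new double bond out of conjugation toward the silyl enol ether, may drain the nitroalkene. The fallback sets out from 9 and 10 and returns at 13. Aldehyde 10 is condensed with n-butylamine (MgSO4, CH2Cl2) to the N-butylimine F8. Stirring F8 with 9 in acetic acid at rt should give 13 by aza-Henry addition and loss of butylamine, with no hydroxyl activation and no amine base present.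

Step 9. Oxygen transfer to a hindered, aryl-stabilised nitronate may be slow enough for oxidation of the electron-rich rings to compete, or the carbonyl may not form cleanly next to the free alcohol. The fallback sets out from 16 and returns at 18. The nitro group is reduced to the ketoxime F9 (SnCl2·2H2O, PhSH, Et3N, MeCN). The oxime is then cleaved reductively (aqueous TiCl3, NH4OAc, THF) to 18, followed by the same K2CO3/MeOH equilibration at C4.

Further compounds
F1 | step 7 | (S)-1-[4-(benzyloxy)-3,5-dimethoxyphenyl]but-3-en-1-ol | C=CC[C@H](O)c1cc(OC)c(OCc2ccccc2)c(OC)c1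
F2 | step 7 | tert-butyl 2-({(1S)-1-[4-(benzyloxy)-3,5-dimethoxyphenyl]but-3-en-1-yl}oxy)acetate | C=CC[C@H](OCC(=O)OC(C)(C)C)c1cc(OC)c(OCc2ccccc2)c(OC)c1
F3 | step 7 | 2-({(1S)-1-[4-(benzyloxy)-3,5-dimethoxyphenyl]but-3-en-1-yl}oxy)acetaldehyde | C=CC[C@H](OCC=O)c1cc(OC)c(OCc2ccccc2)c(OC)c1
F4 | step 7 | 1-[4-(benzyloxy)-3,5-dimethoxyphenyl]-3-({(1S)-1-[4-(benzyloxy)-3,5-dimethoxyphenyl]but-3-en-1-yl}oxy)-1-nitropropan-2-ol (diastereomers) | C=CC[C@H](OCC(O)C([N+](=O)[O-])c1cc(OC)c(OCc2ccccc2)c(OC)c1)c1cc(OC)c(OCc2ccccc2)c(OC)c1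
F5 | step 7 | methanesulfonate of F4 | C=CC[C@H](OCC(OS(C)(=O)=O)C([N+](=O)[O-])c1cc(OC)c(OCc2ccccc2)c(OC)c1)c1cc(OC)c(OCc2ccccc2)c(OC)c1
F6 | step 7 | 2-(benzyloxy)-5-[(1S)-1-({(2E)-3-[4-(benzyloxy)-3,5-dimethoxyphenyl]-3-nitroprop-2-en-1-yl}oxy)but-3-en-1-yl]-1,3-dimethoxybenzene | C=CC[C@H](OC/C=C(/[N+](=O)[O-])c1cc(OC)c(OCc2ccccc2)c(OC)c1)c1cc(OC)c(OCc2ccccc2)c(OC)c1
F7 | step 7 | (3S)-3-[4-(benzyloxy)-3,5-dimethoxyphenyl]-3-({(2E)-3-[4-(benzyloxy)-3,5-dimethoxyphenyl]-3-nitroprop-2-en-1-yl}oxy)propanal | O=CC[C@H](OC/C=C(/[N+](=O)[O-])c1cc(OC)c(OCc2ccccc2)c(OC)c1)c1cc(OC)c(OCc2ccccc2)c(OC)c1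
F8 | step 5 | N-butyl-2-[(tert-butyldimethylsilyl)oxy]ethan-1-imine | CCCCN=CCO[Si](C)(C)C(C)(C)C
F9 | step 9 | [4-(benzyloxy)-3,5-dimethoxyphenyl]{(3R,4R,5S)-5-[4-(benzyloxy)-3,5-dimethoxyphenyl]-4-(hydroxymethyl)tetrahydrofuran-3-yl}methanone oxime | ON=C(c1cc(OC)c(OCc2ccccc2)c(OC)c1)[C@@H]1CO[C@H](c2cc(OC)c(OCc3ccccc3)c(OC)c2)[C@H]1CO
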